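## Analysis of the target

The target 32 is an isoflavan: a chroman (rings A and C) that carries at C3 an aryl ring B, which is fused through O2′ and C3′ to a 2,2-dimethyl-2H-pyran (ring D). Ring A is a fully differentiated phloroglucinol nucleus, with the ring oxygen O1 at C8a, a methoxyl at C5, a free hydroxyl at C7, a prenyl group at C6 between these two, and hydrogen at C8. C3 is the only stereocentre and is R; it lies between the methylene groups C2 and C4, has no neighbour to which it could be related, and must therefore be set in the absolute sense. The sensitive groups are the two phenols, the prenyl alkene next to the 7-hydroxyl and the styrene-like alkene of ring D (both lost under hydrogenation, ozonolysis, electrophilic halogen or strong acid), and the very electron-rich ring A, whose C8–H and benzylic C4–H bonds are open to electrophiles and to hydride-abstracting oxidants. The difficulty is regiochemical rather than stereochemical: three different oxygens and a C-prenyl group on ring A, and on ring B two oxygens, at C2′ and C4′, that must be told apart with a carbon substituent at C3′ between them. The strategy rests on this last motif: C2′(O)–C3′(C)–C4′(O), with C1′ bonded to C3, is a 2-alkyl-4-substituted cyclohexane-1,3-dione at a lower oxidation level, in which C3′ is the only doubly activated carbon and C1′–C6′ and C3′–C4′ are the bonds made when a methyl ketone is annulated with an acrylate.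

## Retrosynthetic reasoning

**32 to 31.** The last operation only removes two methoxymethyl acetals, on O7 and O4′. An acetal is used on O7 because this oxygen must pass through alkoxide, amide base and palladium chemistry, and on O4′ so that both come off together under mild acid.

**31 to 30.** Ring D is opened at the O2′–C(CH3)2 bond, which leaves an ortho-prenylphenol. The forward step is an oxidative cyclisation of the 2′-hydroxyl onto the C3′ prenyl group. It needs O4′ and O7 capped, so that only one phenol–alkene pair can react. It also needs an oxidant that does not abstract hydride from C4 of the 5,7-dioxygenated chroman; this excludes a quinone and points to palladium catalysis under air.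

**30 to 29.** The two phenols of ring B differ in their surroundings: O2′ lies between C1′ (bearing the chroman) and C3′ (bearing the prenyl group), whereas O4′ has only the prenyl group beside it. Cutting the O4′ acetal leads to resorcinol 29, and the forward protection is controlled by size.

**29 to 27 to 25.** Adding two hydrogens at C5′ and C6′ turns the resorcinol into the cyclohexane-1,3-dione 25. This removes the aromatic substitution problem: in 25 the oxygens at C2′ and C4′ are carbonyl groups and C3′ is an enolate carbon. Forward, 25 is converted into the bis(silyloxy)diene 27, which a hydride acceptor aromatises at low temperature.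

**25 to 24 and 4.** The bond from C3′ to the prenyl CH2 is cut. C3′ is the only carbon of 24 flanked by two carbonyl groups, so an allylic alkylation with carbonate 4 can place the prenyl group only there. On an aromatic ring B, C5′ would compete.

**24 to 21 and 22 (key disconnection).** Ring B is cut at C1′–C6′ and C3′–C4′. This releases C4′, C5′ and C6′ as methyl acrylate 22 and leaves C1′, C2′ and C3′ as the acetonyl side chain of ketone 21, so every substituted carbon of ring B comes from a defined position of a simple chain. In 21 the stereocentre C3 is β to the carbonyl and cannot be enolised, there or later. Forward, the ketone must add to 22 through its methylene carbon and then close through its methyl carbon; the first of these is the selectivity on which the route depends.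

**21 to 20 to 19.** After removal of the O7 acetal, ring C is opened at O1–C2 to the phenol alcohol 19. Two phenols are free in 19, but only the one ortho to the benzylic carbon can reach the primary carbinol. The ring closure itself therefore distinguishes O1 from O7, which is why both can be carried through the earlier steps under the same protecting group.

**19 to 18 to 17 to 15 and 9.** Compound 19 is the deprotected form of 18, and 18 is the reduction product of imide 17, which is cut at C3–C4. This places the stereocentre α to an imide carbonyl, where an Evans alkylation of 15 with the benzylic bromide 9 sets it with a predictable sense. The imide carbon becomes C2 and the ketal chain of 15 is the latent acetonyl group.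

**9 back to 1.** The benzylic carbon (C4) is the formyl carbon of 1. In 1 the hydroxyl para to the aldehyde and one ortho hydroxyl can be protected while the other ortho hydroxyl stays hydrogen-bonded and free (2). That oxygen is used twice: as the anchor of an O-allylation and Claisen sequence (5 to 6) that can deliver the prenyl group only to the adjacent carbon, and as the site of methylation (7). The methoxyl is thus fixed next to the prenyl group without any selective aromatic substitution; reduction and bromination (8, 9) follow.

**15 to 12 and 13; 12 to 11 to 10; 4 to 3.** The acyl part of 15 is ethyl levulinate 10 with its ketone masked as a dioxolane, attached to the commercial auxiliary 13. Carbonate 4, the allyl donor for both prenyl groups, comes from alcohol 3.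

## Alternatives that were turned down

**Alternative 1:** Ring C is cut at C3–C4 and at O1–C2, with C2 at the lactone oxidation level. Base would release the ring A quinone methide A3 from sulfone A1, and a chiral N-heterocyclic carbene would activate the ring B arylacetic ester A2 as a nucleophile at its α-carbon; formal [4+2] union would give chroman-2-one A4.
- For: it is convergent, both aromatic rings are complete before the union, chirality is catalytic, and ring C forms in one step. On these points it is stronger than the chosen route.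
- Against: the methide carbon of A3 is unsubstituted, so the only stereocentre created is C3 of A4, α to a lactone carbonyl and benzylic to an electron-rich arene. This is the most acidic C–H of the molecule, formed under the basic conditions that generate A3 and then exposed to hydride reduction.
- Against: the lactone carbonyl must be removed by reduction to the phenol alcohol and re-closure, at least two further steps.
- Against: A2 needs its own regiocontrolled synthesis of the 2′,4′-dioxygenated, 3′-carbon-substituted chromene, which only moves the ring B problem.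
- In its place the chosen route offers a stereocentre that is never α to a carbonyl after step 12, set by an auxiliary of known facial sense, and a ring B whose substitution pattern follows from its construction.

**Alternative 2:** Ring A is cut at C8–C8a, C5–C6, C7–C8 and C4a–C5. Irradiation of the dihydropyranyl diazo ketone A5 with siloxyalkyne A6 would trigger Wolff rearrangement, [2+2] addition, four-electron ring opening and six-electron closure, giving phenol A7.
- For: O1, O5 and O7 arrive already differentiated (ring ether, free phenol, silyl ether) and the prenyl group is placed by the alkyne. On ring A this is more economical than the five steps the chosen route spends on aldehyde 7.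
- Against: A5 must already hold the C3 stereocentre, ring C and a protected ring B, so a separate asymmetric synthesis of a 3-aryl-6-acyl dihydropyran precedes the key step.
- Against: the ketene formed on irradiation meets two other π-systems, the terminal alkyne of the propargyl ether and the prenyl alkene of A6, and the thermal part of the cascade overlaps with the temperature range of the propargyl Claisen rearrangement.
- Against: methylation of the hindered 5-hydroxyl, chromene formation and desilylation still follow.
- In its place the chosen route offers ordinary thermal chemistry throughout and sets the stereocentre early and robustly; its oxygen differentiation comes from hydrogen bonding in 1.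

**Alternative 3:** Ring C is cut at C4–C4a and O1–C2. A chiral primary amine would activate the 2-arylacrolein A9 towards conjugate attack by the ortho carbon of the symmetric phenol A8. Enantioselective protonation at the α-carbon would create C3, and the phenol would close the lactol A10.
- For: it has the fewest steps, is catalytic and convergent, and the symmetry of A8 removes any regiochemical question in the C–C bond formation. On step count it is clearly ahead.
- Against: the same symmetry is its flaw for this target. A10 carries identical acetals on O5 and O7, and once ring C is closed nothing distinguishes them chemically, so the 5-methoxy-7-hydroxy pattern cannot be reached without giving up the symmetric phenol.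
- Against: C3 is set by protonation and sits α to a masked aldehyde; ring–chain tautomerism of the lactol exposes an α-aryl aldehyde that racemises easily.
- Against: removing the lactol oxygen needs either an acidic silane reduction, which is incompatible with acetals, prenyl group and chromene, or reduction and re-closure.
- In its place the chosen route is longer but delivers O5 and O7 differentiated from the first step and a stereocentre that cannot epimerise.

Key step: step 16

Remark on the chemistry: prenyl stands for 3-methylbut-2-en-1-yl and chroman for 3,4-dihydro-2H-chromene; diones 24 and 25 are written as diketones although they should be largely enolised, and 19 may equilibrate with its cyclic hemiketal.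

## Route

Step 1
Reactants: 1 2,4,6-trihydroxybenzaldehyde
Product: 2 2-hydroxy-4,6-bis(methoxymethoxy)benzaldehyde
Conditions: MOMCl (2.2 equiv), i-Pr2NEt (2.5 equiv), CH2Cl2, 0 °C to rt
Reagents that add atoms: chloromethyl methyl ether, COCCl
Why: Williamson-type O-alkylation; the hydroxyl para to the formyl group and one ortho hydroxyl react, whereas the remaining ortho hydroxyl is deactivated by its hydrogen bond to the carbonyl, which singles out the oxygen that later becomes the 5-methoxyl.

Step 2
Reactants: 3 2-methylbut-3-en-2-ol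
Product: 4 methyl 2-methylbut-3-en-2-yl carbonate
Conditions: ClCO2Me (1.3 equiv), pyridine (2 equiv), DMAP (cat.), CH2Cl2, 0 °C to rt
Reagents that add atoms: methyl chloroformate, COC(=O)Cl
Why: Nucleophile-catalysed acylation of a tertiary allylic alcohol by a chloroformate; the carbonate is the allyl donor for steps 3 and 17.

Step 3
Reactants: 2 2-hydroxy-4,6-bis(methoxymethoxy)benzaldehyde; 4 methyl 2-methylbut-3-en-2-yl carbonate
Product: 5 2,4-bis(methoxymethoxy)-6-[(2-methylbut-3-en-2-yl)oxy]benzaldehyde
Conditions: Pd(PPh3)4 (3 mol %), THF, 4 Å MS, 0 °C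
Reagents that add atoms: none
Why: Tsuji–Trost O-allylation; zerovalent palladium ionises 4 with loss of CO2 and methoxide, the methoxide deprotonates the phenol, and the phenoxide attacks the 1,1-dimethylallyl palladium cation at its more substituted terminus under kinetic control at low temperature, giving the tertiary ether needed for step 4.

Step 4
Reactants: 5 2,4-bis(methoxymethoxy)-6-[(2-methylbut-3-en-2-yl)oxy]benzaldehyde
Product: 6 2-hydroxy-4,6-bis(methoxymethoxy)-3-prenylbenzaldehyde
Conditions: PhMe, 110 °C
Reagents that add atoms: none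
Why: Aromatic Claisen rearrangement, a [3,3]-sigmatropic shift followed by tautomerisation; one of the two positions ortho to the ether oxygen carries the formyl group, so the allyl unit can only arrive at C3, with allylic inversion, as a prenyl group.

Step 5
Reactants: 6 2-hydroxy-4,6-bis(methoxymethoxy)-3-prenylbenzaldehyde
Product: 7 2-methoxy-4,6-bis(methoxymethoxy)-3-prenylbenzaldehyde
Conditions: MeI (3 equiv), K2CO3 (2 equiv), DMF, 40 °C
Reagents that add atoms: iodomethane, CI
Why: Williamson methylation of the chelated, hindered phenol in a dipolar aprotic solvent; acetals, aldehyde and prenyl group are inert to K2CO3 and MeI.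

Step 6
Reactants: 7 2-methoxy-4,6-bis(methoxymethoxy)-3-prenylbenzaldehyde
Product: 8 [2-methoxy-4,6-bis(methoxymethoxy)-3-prenylphenyl]methanol
Conditions: NaBH4 (1.5 equiv), MeOH–THF, 0 °C
Reagents that add atoms: none
Why: Hydride reduction of the aryl aldehyde to the benzylic alcohol; nothing else in 7 is reducible by NaBH4.

Step 7
Reactants: 8 [2-methoxy-4,6-bis(methoxymethoxy)-3-prenylphenyl]methanol
Product: 9 2-(bromomethyl)-3-methoxy-1,5-bis(methoxymethoxy)-4-prenylbenzene
Conditions: CBr4 (1.2 equiv), PPh3 (1.2 equiv), 2,6-lutidine (0.3 equiv), CH2Cl2, −20 to 0 °C; pentane, filtration; used at once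
Reagents that add atoms: tetrabromomethane, BrC(Br)(Br)Br
Why: Appel bromination under neutral, buffered conditions that spare the acid-labile acetals; the trioxygenated benzylic bromide ionises easily and is therefore only freed from Ph3PO by precipitation and taken on without chromatography.

Step 8
Reactants: 10 ethyl 4-oxopentanoate (ethyl levulinate)
Product: 11 ethyl 3-(2-methyl-1,3-dioxolan-2-yl)propanoate
Conditions: HOCH2CH2OH (2 equiv), TsOH·H2O (2 mol %), PhMe, reflux, Dean–Stark
Reagents that add atoms: ethane-1,2-diol, OCCO
Why: Acid-catalysed ketalisation with azeotropic removal of water; it masks the ketone so that only the imide is enolised in step 11.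

Step 9
Reactants: 11 ethyl 3-(2-methyl-1,3-dioxolan-2-yl)propanoate
Product: 12 3-(2-methyl-1,3-dioxolan-2-yl)propanoic acid
Conditions: NaOH (1.2 equiv), MeOH–H2O, rt; then 1 M HCl to pH 4, 0 °C
Reagents that add atoms: sodium hydroxide, [Na+].[OH-]
Why: Saponification of the ethyl ester; acidification only to pH 4 in the cold keeps the dioxolane.

Step 10
Reactants: 12 3-(2-methyl-1,3-dioxolan-2-yl)propanoic acid; 13 (4R)-4-benzyl-1,3-oxazolidin-2-one
Product: 15 (4R)-4-benzyl-3-[3-(2-methyl-1,3-dioxolan-2-yl)propanoyl]-1,3-oxazolidin-2-one, via mixed pivalic anhydride 14 (not isolated)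
Conditions: t-BuCOCl (1.05 equiv), Et3N (2.5 equiv), THF, −20 °C; then LiCl (1.1 equiv), 13 (1.0 equiv), −20 °C to rt
Reagents that add atoms: none
Why: N-Acylation of the oxazolidinone through the mixed pivalic anhydride with LiCl and Et3N, the standard way to attach the Evans auxiliary without strong base.

Step 11
Reactants: 15 (4R)-4-benzyl-3-[3-(2-methyl-1,3-dioxolan-2-yl)propanoyl]-1,3-oxazolidin-2-one; 9 2-(bromomethyl)-3-methoxy-1,5-bis(methoxymethoxy)-4-prenylbenzene
Product: 17 (4R)-4-benzyl-3-[(2R)-2-{[2-methoxy-4,6-bis(methoxymethoxy)-3-prenylphenyl]methyl}-3-(2-methyl-1,3-dioxolan-2-yl)propanoyl]-1,3-oxazolidin-2-one, via sodium Z-enolate 16 (not isolated)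
Conditions: 15 (1.5 equiv), NaN(SiMe3)2 (1.5 equiv), THF, −78 °C; then 9 (1.0 equiv), −78 to −30 °C
Reagents that add atoms: none
Why: Evans asymmetric alkylation; NaN(SiMe3)2 gives the chelated Z-enolate 16, whose face on the side of the benzyl group of the (4R)-auxiliary is blocked, so the bromide adds from the opposite face and sets the future C3 as (2R). The enolate is used in excess because 9 is the more valuable and less stable partner.

Step 12
Reactants: 17 (4R)-4-benzyl-3-[(2R)-2-{[2-methoxy-4,6-bis(methoxymethoxy)-3-prenylphenyl]methyl}-3-(2-methyl-1,3-dioxolan-2-yl)propanoyl]-1,3-oxazolidin-2-one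
Product: 18 (2R)-2-{[2-methoxy-4,6-bis(methoxymethoxy)-3-prenylphenyl]methyl}-3-(2-methyl-1,3-dioxolan-2-yl)propan-1-ol
Conditions: LiBH4 (2 equiv), MeOH (2 equiv), THF, 0 °C
Reagents that add atoms: none
Why: Reductive cleavage of the N-acyl oxazolidinone to the primary alcohol with recovery of 13; the stereocentre is now flanked by three methylene groups and cannot epimerise from here on.

Step 13
Reactants: 18 (2R)-2-{[2-methoxy-4,6-bis(methoxymethoxy)-3-prenylphenyl]methyl}-3-(2-methyl-1,3-dioxolan-2-yl)propan-1-ol
Product: 19 (4R)-4-[(4,6-dihydroxy-2-methoxy-3-prenylphenyl)methyl]-5-hydroxypentan-2-one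
Conditions: 3 M aq HCl–MeOH (1:3), 45 °C; then H2O
Reagents that add atoms: water, O
Why: Acid-catalysed cleavage of both aryl acetals and of the dioxolane in one operation; methanol traps the formaldehyde unit as its dimethyl acetal so that the electron-rich ring is not hydroxymethylated, and the dilute acid should leave the prenyl group uncyclised.

Step 14
Reactants: 19 (4R)-4-[(4,6-dihydroxy-2-methoxy-3-prenylphenyl)methyl]-5-hydroxypentan-2-one
Product: 20 1-[(3R)-7-hydroxy-5-methoxy-6-prenylchroman-3-yl]propan-2-one
Conditions: PPh3 (1.3 equiv), DIAD (1.3 equiv), THF (0.02 M), 0 °C to rt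
Reagents that add atoms: none
Why: Intramolecular Mitsunobu etherification (6-exo-tet); only the phenol ortho to the benzylic carbon can reach the activated primary carbinol, so ring C closes through O1 and the other phenol, the future 7-hydroxyl, stays free, with high dilution suppressing intermolecular etherification.

Step 15
Reactants: 20 1-[(3R)-7-hydroxy-5-methoxy-6-prenylchroman-3-yl]propan-2-one
Product: 21 1-[(3R)-5-methoxy-7-(methoxymethoxy)-6-prenylchroman-3-yl]propan-2-one
Conditions: MOMCl (1.5 equiv), i-Pr2NEt (2 equiv), CH2Cl2, 0 °C to rt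
Reagents that add atoms: chloromethyl methyl ether, COCCl
Why: Williamson-type acetal protection of the single remaining phenol; O7 has to be inert to KOt-Bu, LiN(i-Pr)2 and zerovalent palladium in the following steps.

Step 16
Reactants: 21 1-[(3R)-5-methoxy-7-(methoxymethoxy)-6-prenylchroman-3-yl]propan-2-one; 22 methyl prop-2-enoate (methyl acrylate)
Product: 24 4-[(3R)-5-methoxy-7-(methoxymethoxy)-6-prenylchroman-3-yl]cyclohexane-1,3-dione (both epimers at C4), via Michael adduct keto ester 23 (not isolated)
Conditions: KOt-Bu (2.2 equiv), THF, −10 °C; 22 (1.05 equiv) added over 1 h; then rt; 1 M HCl to pH 4, 0 °C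
Reagents that add atoms: none
Why: Consecutive Michael–Claisen annulation, the known route from substituted acetones and acrylates to 4-substituted cyclohexane-1,3-diones. KOt-Bu equilibrates the two enolates of 21 through the tert-butanol it forms, and the more substituted enolate adds to 22, creating C1′–C6′ and keto ester 23. Proton transfer then gives the methyl ketone enolate, which acylates on the ester carbonyl in a 6-exo-trig Claisen closure that forms C3′–C4′ and the carbocycle of ring B with loss of methoxide. Deprotonation of the dione to its stabilised enolate is irreversible under the conditions and pulls the sequence forward. The one new stereocentre, C1′, is not controlled and need not be, since it is epimerisable and becomes an aromatic carbon in step 19. The selectivity that matters is addition through the methylene rather than the methyl α-carbon; it relies on thermodynamic enolate control (excess alkoxide, low temperature, slow addition of 22), the methylene enolate being the more substituted one, although the branch at C3 makes this the point of greatest risk. C3 is β to the ketone and carries no acidic hydrogen, and acetal, aryl ether and prenyl groups are inert to alkoxide.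

Step 17
Reactants: 24 4-[(3R)-5-methoxy-7-(methoxymethoxy)-6-prenylchroman-3-yl]cyclohexane-1,3-dione; 4 methyl 2-methylbut-3-en-2-yl carbonate
Product: 25 4-[(3R)-5-methoxy-7-(methoxymethoxy)-6-prenylchroman-3-yl]-2-prenylcyclohexane-1,3-dione
Conditions: Pd(PPh3)4 (5 mol %), 4 (1.0 equiv), THF, 0 °C to rt
Reagents that add atoms: none
Why: Tsuji–Trost C-allylation; the same 1,1-dimethylallyl palladium complex is now attacked by the soft, bulky dione enolate at its unsubstituted terminus, and any O-allylated enol ether re-ionises under zerovalent palladium, so material funnels to C3′, the only carbon flanked by both carbonyls. One equivalent of 4 limits double alkylation.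

Step 18
Reactants: 25 4-[(3R)-5-methoxy-7-(methoxymethoxy)-6-prenylchroman-3-yl]-2-prenylcyclohexane-1,3-dione
Product: 27 (3R)-3-[2,4-bis(trimethylsilyloxy)-3-prenylcyclohexa-2,4-dien-1-yl]-5-methoxy-7-(methoxymethoxy)-6-prenylchroman, via dilithium dienediolate 26 (not isolated)
Conditions: LiN(i-Pr)2 (2.3 equiv), THF, −78 to −20 °C; then Me3SiCl (3 equiv), −78 °C to rt; pentane, filtration under Ar; used crude
Reagents that add atoms: chlorotrimethylsilane, C[Si](C)(C)Cl
Why: Double enolisation and O-silylation, the standard preparation of 1,3-bis(silyloxy)-1,3-dienes from 1,3-dicarbonyl compounds; the first equivalent of base gives the dione enolate, the second removes a proton from the unhindered C5′ methylene, and Me3SiCl traps both oxygens.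

Step 19
Reactants: 27 (3R)-3-[2,4-bis(trimethylsilyloxy)-3-prenylcyclohexa-2,4-dien-1-yl]-5-methoxy-7-(methoxymethoxy)-6-prenylchroman
Product: 29 4-[(3R)-5-methoxy-7-(methoxymethoxy)-6-prenylchroman-3-yl]-2-prenylbenzene-1,3-diol, via bis(trimethylsilyl) aryl ether 28 (not isolated)
Conditions: DDQ (1.05 equiv), 2,6-lutidine (1.5 equiv), CH2Cl2, −40 to 0 °C; then MeOH, rt
Reagents that add atoms: none
Why: Dehydrogenation by hydride abstraction; DDQ removes hydride from C6′ of the electron-rich bis(silyloxy)diene, loss of the C1′ proton gives arene 28, and methanolysis of the labile aryl silyl ethers frees the resorcinol. At low temperature the diene should react far faster than the benzylic C4–H bonds of ring A, and 2,6-lutidine buffers the hydroquinone.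

Step 20
Reactants: 29 4-[(3R)-5-methoxy-7-(methoxymethoxy)-6-prenylchroman-3-yl]-2-prenylbenzene-1,3-diol
Product: 30 6-[(3R)-5-methoxy-7-(methoxymethoxy)-6-prenylchroman-3-yl]-3-(methoxymethoxy)-2-prenylphenol
Conditions: MOMCl (1.05 equiv), i-Pr2NEt (1.5 equiv), CH2Cl2, −20 to 0 °C
Reagents that add atoms: chloromethyl methyl ether, COCCl
Why: Sterically controlled Williamson-type protection; the 4′-hydroxyl has one ortho substituent, whereas the 2′-hydroxyl is flanked by the chroman at C1′ and the prenyl group at C3′, so one equivalent of reagent at low temperature should cap O4′ and leave the 2′-hydroxyl free for ring closure.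

Step 21
Reactants: 30 6-[(3R)-5-methoxy-7-(methoxymethoxy)-6-prenylchroman-3-yl]-3-(methoxymethoxy)-2-prenylphenol
Product: 31 (3R)-5-methoxy-7-(methoxymethoxy)-3-[5-(methoxymethoxy)-2,2-dimethyl-2H-chromen-8-yl]-6-prenylchroman
Conditions: Pd(dba)2 (10 mol %), KHCO3 (1.1 equiv), DMSO–H2O (9:1), air, 60 °C
Reagents that add atoms: none
Why: Wacker-type oxidative cyclisation of an o-prenylphenol; divalent palladium formed from Pd(dba)2 and air activates the ring B alkene, the 2′-phenoxide attacks its more substituted carbon (6-endo oxypalladation), and β-hydride elimination towards the benzylic carbon gives the 2,2-dimethyl-2H-chromene. The ring A prenyl group has no free hydroxyl neighbour, and this oxidant, unlike a quinone, leaves the C4–H bonds of the electron-rich chroman alone.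

Step 22
Reactants: 31 (3R)-5-methoxy-7-(methoxymethoxy)-3-[5-(methoxymethoxy)-2,2-dimethyl-2H-chromen-8-yl]-6-prenylchroman
Product: 32 8-[(3R)-7-hydroxy-5-methoxy-6-prenylchroman-3-yl]-2,2-dimethyl-2H-chromen-5-ol
Conditions: 3 M aq HCl–MeOH (1:4), 40 °C, Ar
Reagents that add atoms: none
Why: Acid-catalysed cleavage of the two aryl methoxymethyl acetals in methanol, which traps formaldehyde as dimethoxymethane; dilute acid at 40 °C is the usual deprotection for prenylated and pyrano-fused polyphenols and should leave chromene, prenyl group and C3 untouched.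

## Compound list

1 | 2,4,6-trihydroxybenzaldehyde | O=Cc1c(O)cc(O)cc1O | starting material
2 | 2-hydroxy-4,6-bis(methoxymethoxy)benzaldehyde | COCOc1cc(O)c(C=O)c(OCOC)c1 | intermediate
3 | 2-methylbut-3-en-2-ol | CC(C)(O)C=C | starting material
4 | methyl 2-methylbut-3-en-2-yl carbonate | COC(=O)OC(C)(C)C=C | intermediate
5 | 2,4-bis(methoxymethoxy)-6-[(2-methylbut-3-en-2-yl)oxy]benzaldehyde | COCOc1cc(OC(C)(C)C=C)c(C=O)c(OCOC)c1 | intermediate
6 | 2-hydroxy-4,6-bis(methoxymethoxy)-3-(3-methylbut-2-en-1-yl)benzaldehyde | COCOc1cc(OCOC)c(C=O)c(O)c1CC=C(C)C | intermediate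
7 | 2-methoxy-4,6-bis(methoxymethoxy)-3-(3-methylbut-2-en-1-yl)benzaldehyde | COCOc1cc(OCOC)c(C=O)c(OC)c1CC=C(C)C | intermediate
8 | [2-methoxy-4,6-bis(methoxymethoxy)-3-(3-methylbut-2-en-1-yl)phenyl]methanol | COCOc1cc(OCOC)c(CO)c(OC)c1CC=C(C)C | intermediate
9 | 2-(bromomethyl)-3-methoxy-1,5-bis(methoxymethoxy)-4-(3-methylbut-2-en-1-yl)benzene | COCOc1cc(OCOC)c(CBr)c(OC)c1CC=C(C)C | intermediate
10 | ethyl 4-oxopentanoate (ethyl levulinate) | CCOC(=O)CCC(C)=O | starting material
11 | ethyl 3-(2-methyl-1,3-dioxolan-2-yl)propanoate | CCOC(=O)CCC1(C)OCCO1 | intermediate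
12 | 3-(2-methyl-1,3-dioxolan-2-yl)propanoic acid | OC(=O)CCC1(C)OCCO1 | intermediate
13 | (4R)-4-benzyl-1,3-oxazolidin-2-one | O=C1N[C@H](Cc2ccccc2)CO1 | starting material
14 | 2,2-dimethylpropanoic 3-(2-methyl-1,3-dioxolan-2-yl)propanoic anhydride | CC(C)(C)C(=O)OC(=O)CCC1(C)OCCO1 | intermediate (not isolated)
15 | (4R)-4-benzyl-3-[3-(2-methyl-1,3-dioxolan-2-yl)propanoyl]-1,3-oxazolidin-2-one | CC1(CCC(=O)N2[C@H](Cc3ccccc3)COC2=O)OCCO1 | intermediate
16 | sodium (1Z)-1-[(4R)-4-benzyl-2-oxo-1,3-oxazolidin-3-yl]-3-(2-methyl-1,3-dioxolan-2-yl)prop-1-en-1-olate | [Na+].CC1(C/C=C(\[O-])N2[C@H](Cc3ccccc3)COC2=O)OCCO1 | intermediate (not isolated)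
17 | (4R)-4-benzyl-3-[(2R)-2-{[2-methoxy-4,6-bis(methoxymethoxy)-3-(3-methylbut-2-en-1-yl)phenyl]methyl}-3-(2-methyl-1,3-dioxolan-2-yl)propanoyl]-1,3-oxazolidin-2-one | COCOc1cc(OCOC)c(C[C@H](CC2(C)OCCO2)C(=O)N2[C@H](Cc3ccccc3)COC2=O)c(OC)c1CC=C(C)C | intermediate
18 | (2R)-2-{[2-methoxy-4,6-bis(methoxymethoxy)-3-(3-methylbut-2-en-1-yl)phenyl]methyl}-3-(2-methyl-1,3-dioxolan-2-yl)propan-1-ol | COCOc1cc(OCOC)c(C[C@H](CC2(C)OCCO2)CO)c(OC)c1CC=C(C)C | intermediate
19 | (4R)-4-{[4,6-dihydroxy-2-methoxy-3-(3-methylbut-2-en-1-yl)phenyl]methyl}-5-hydroxypentan-2-one | COc1c(CC=C(C)C)c(O)cc(O)c1C[C@H](CC(C)=O)CO | intermediate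
20 | 1-[(3R)-7-hydroxy-5-methoxy-6-(3-methylbut-2-en-1-yl)-3,4-dihydro-2H-chromen-3-yl]propan-2-one | COc1c(CC=C(C)C)c(O)cc2c1C[C@H](CC(C)=O)CO2 | intermediate
21 | 1-[(3R)-5-methoxy-7-(methoxymethoxy)-6-(3-methylbut-2-en-1-yl)-3,4-dihydro-2H-chromen-3-yl]propan-2-one | COc1c(CC=C(C)C)c(OCOC)cc2c1C[C@H](CC(C)=O)CO2 | intermediate
22 | methyl prop-2-enoate (methyl acrylate) | C=CC(=O)OC | starting material
23 | methyl 4-[(3R)-5-methoxy-7-(methoxymethoxy)-6-(3-methylbut-2-en-1-yl)-3,4-dihydro-2H-chromen-3-yl]-5-oxohexanoate (both epimers at C4) | COc1c(CC=C(C)C)c(OCOC)cc2c1C[C@H](C(CCC(=O)OC)C(C)=O)CO2 | intermediate (not isolated)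
24 | 4-[(3R)-5-methoxy-7-(methoxymethoxy)-6-(3-methylbut-2-en-1-yl)-3,4-dihydro-2H-chromen-3-yl]cyclohexane-1,3-dione (both epimers at C4) | COc1c(CC=C(C)C)c(OCOC)cc2c1C[C@H](C1CCC(=O)CC1=O)CO2 | intermediate
25 | 4-[(3R)-5-methoxy-7-(methoxymethoxy)-6-(3-methylbut-2-en-1-yl)-3,4-dihydro-2H-chromen-3-yl]-2-(3-methylbut-2-en-1-yl)cyclohexane-1,3-dione (epimers) | COc1c(CC=C(C)C)c(OCOC)cc2c1C[C@H](C1CCC(=O)C(CC=C(C)C)C1=O)CO2 | intermediate
26 | dilithium 6-[(3R)-5-methoxy-7-(methoxymethoxy)-6-(3-methylbut-2-en-1-yl)-3,4-dihydro-2H-chromen-3-yl]-2-(3-methylbut-2-en-1-yl)cyclohexa-1,3-diene-1,3-diolate | [Li+].[Li+].COc1c(CC=C(C)C)c(OCOC)cc2c1C[C@H](C1CC=C([O-])C(CC=C(C)C)=C1[O-])CO2 | intermediate (not isolated)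
27 | (3R)-3-[2,4-bis(trimethylsilyloxy)-3-(3-methylbut-2-en-1-yl)cyclohexa-2,4-dien-1-yl]-5-methoxy-7-(methoxymethoxy)-6-(3-methylbut-2-en-1-yl)-3,4-dihydro-2H-chromene (epimers at the ring carbon) | COc1c(CC=C(C)C)c(OCOC)cc2c1C[C@H](C1CC=C(O[Si](C)(C)C)C(CC=C(C)C)=C1O[Si](C)(C)C)CO2 | intermediate
28 | (3R)-3-[2,4-bis(trimethylsilyloxy)-3-(3-methylbut-2-en-1-yl)phenyl]-5-methoxy-7-(methoxymethoxy)-6-(3-methylbut-2-en-1-yl)-3,4-dihydro-2H-chromene | COc1c(CC=C(C)C)c(OCOC)cc2c1C[C@H](c1ccc(O[Si](C)(C)C)c(CC=C(C)C)c1O[Si](C)(C)C)CO2 | intermediate (not isolated)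
29 | 4-[(3R)-5-methoxy-7-(methoxymethoxy)-6-(3-methylbut-2-en-1-yl)-3,4-dihydro-2H-chromen-3-yl]-2-(3-methylbut-2-en-1-yl)benzene-1,3-diol | COc1c(CC=C(C)C)c(OCOC)cc2c1C[C@H](c1ccc(O)c(CC=C(C)C)c1O)CO2 | intermediate
30 | 6-[(3R)-5-methoxy-7-(methoxymethoxy)-6-(3-methylbut-2-en-1-yl)-3,4-dihydro-2H-chromen-3-yl]-3-(methoxymethoxy)-2-(3-methylbut-2-en-1-yl)phenol | COc1c(CC=C(C)C)c(OCOC)cc2c1C[C@H](c1ccc(OCOC)c(CC=C(C)C)c1O)CO2 | intermediate
31 | (3R)-5-methoxy-7-(methoxymethoxy)-3-[5-(methoxymethoxy)-2,2-dimethyl-2H-chromen-8-yl]-6-(3-methylbut-2-en-1-yl)-3,4-dihydro-2H-chromene | COc1c(CC=C(C)C)c(OCOC)cc2c1C[C@H](c1ccc(OCOC)c3c1OC(C)(C)C=C3)CO2 | intermediate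
32 | 8-[(3R)-7-hydroxy-5-methoxy-6-(3-methylbut-2-en-1-yl)-3,4-dihydro-2H-chromen-3-yl]-2,2-dimethyl-2H-chromen-5-ol | COc1c(CC=C(C)C)c(O)cc2c1C[C@H](c1ccc(O)c3c1OC(C)(C)C=C3)CO2 | target

## Step count and least certain steps

Total step count: 22. Longest linear sequence: 18 steps (1, 3 to 7, 11 to 22) from 1.

**Step 16 (key step).** The likely failure is conjugate addition through the methyl enolate instead of the hindered, β-branched methylene enolate, leading to annulation with the wrong regiochemistry, together with repeated addition to 22. Both arise when kinetic deprotonation outruns enolate equilibration. Fallback, setting out from 21 and returning at 24: the methyl group of 21 is acylated with dimethyl carbonate and NaH to give methyl 4-[(3R)-5-methoxy-7-(methoxymethoxy)-6-prenylchroman-3-yl]-3-oxobutanoate F7. LiN(i-Pr)2 (2.2 equiv) converts it into the dilithium dienediolate F8, which can react with 22 only at its γ-carbon, the former methylene, to give dimethyl 4-[(3R)-5-methoxy-7-(methoxymethoxy)-6-prenylchroman-3-yl]-3-oxoheptanedioate F9. NaOMe in MeOH closes it by Dieckmann condensation to methyl 3-[(3R)-5-methoxy-7-(methoxymethoxy)-6-prenylchroman-3-yl]-2,6-dioxocyclohexane-1-carboxylate F10, and aqueous NaOH followed by mild acid and warming hydrolyses and decarboxylates this to 24. The regiochemistry is then fixed by the position of the ester, at the cost of three extra steps.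

**Steps 7 and 11.** Ionisation and self-alkylation of the trioxygenated benzylic bromide 9 before it meets enolate 16 would starve the alkylation; three oxygen donors ortho and para to the benzylic carbon make this the most fragile intermediate of the route. Fallback, setting out from 7 and returning at 19, with nucleophile and electrophile exchanged:
- Reductive Knoevenagel condensation of 7 with 2,2-dimethyl-1,3-dioxane-4,6-dione and diethyl 2,6-dimethyl-1,4-dihydropyridine-3,5-dicarboxylate (L-proline cat., EtOH) gives 5-{[2-methoxy-4,6-bis(methoxymethoxy)-3-prenylphenyl]methyl}-2,2-dimethyl-1,3-dioxane-4,6-dione F1.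
- Pyridine–water at 100 °C gives 3-[2-methoxy-4,6-bis(methoxymethoxy)-3-prenylphenyl]propanoic acid F2.
- Coupling with (4S)-4-benzyl-1,3-oxazolidin-2-one (DCC, DMAP) gives the N-(3-arylpropanoyl)oxazolidinone F3.
- Its sodium Z-enolate F4 (NaN(SiMe3)2, −78 °C) is alkylated with 3-bromo-2-methoxyprop-1-ene, a stable acetonyl equivalent, to give the (2R)-2-(arylmethyl)-4-methoxypent-4-enoyl imide F5.
- LiBH4 gives (2R)-4-methoxy-2-{[2-methoxy-4,6-bis(methoxymethoxy)-3-prenylphenyl]methyl}pent-4-en-1-ol F6, and the conditions of step 13 hydrolyse its enol ether and acetals to 19.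

Because the aryl group is now in the acyl part and the acetonyl unit is the electrophile, the enantiomeric auxiliary is needed for the same (R) centre.

**Step 17.** Over-alkylation at C3′, and attack through oxygen or at the tertiary allyl terminus, are the likely losses, because the mono-prenylated dione is still acidic and nucleophilic. Fallback, from 24 to 25, which makes no new compound (F0): direct SN2 alkylation of the potassium enolate of 24 with prenyl bromide in aqueous KOH, where hydrogen bonding to the enolate oxygens favours reaction at carbon and no allyl transposition is possible. Any O-prenyl enol ether is hydrolysed back to 24 with dilute acid and recycled.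

**Steps 18 and 19.** Incomplete second silylation would leave material that cannot be aromatised cleanly, and a sluggish oxidation would give DDQ time to abstract hydride from C4 of ring A. Fallback, from 27 to 29: Saegusa–Ito oxidation with Pd(OAc)2 in MeCN. Divalent palladium attacks the C5′ terminus of the diene, β-hydride elimination from C6′ and tautomerisation give 4-[(3R)-5-methoxy-7-(methoxymethoxy)-6-prenylchroman-3-yl]-2-prenyl-3-(trimethylsilyloxy)phenol F11, and methanol cleaves this to 29. This oxidant has no affinity for benzylic C–H bonds.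

**Step 21.** Cyclisation in the five-membered exo mode, or slow turnover at the hindered 2′-hydroxyl, is the main concern. Fallback, from 30 to 31, which makes no new compound (F0): hydride abstraction with DDQ (1.0 equiv, benzene, rt), which converts the o-prenylphenol into an o-quinone methide that closes by oxa-6π electrocyclisation. The contact time must be kept short because of the C4–H bonds of ring A.

## Further compounds

F1 | step 11 | 5-{[2-methoxy-4,6-bis(methoxymethoxy)-3-(3-methylbut-2-en-1-yl)phenyl]methyl}-2,2-dimethyl-1,3-dioxane-4,6-dione | COCOc1cc(OCOC)c(CC2C(=O)OC(C)(C)OC2=O)c(OC)c1CC=C(C)C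
F2 | step 11 | 3-[2-methoxy-4,6-bis(methoxymethoxy)-3-(3-methylbut-2-en-1-yl)phenyl]propanoic acid | COCOc1cc(OCOC)c(CCC(=O)O)c(OC)c1CC=C(C)C
F3 | step 11 | (4S)-4-benzyl-3-{3-[2-methoxy-4,6-bis(methoxymethoxy)-3-(3-methylbut-2-en-1-yl)phenyl]propanoyl}-1,3-oxazolidin-2-one | COCOc1cc(OCOC)c(CCC(=O)N2[C@@H](Cc3ccccc3)COC2=O)c(OC)c1CC=C(C)C
F4 | step 11 | sodium (1Z)-1-[(4S)-4-benzyl-2-oxo-1,3-oxazolidin-3-yl]-3-[2-methoxy-4,6-bis(methoxymethoxy)-3-(3-methylbut-2-en-1-yl)phenyl]prop-1-en-1-olate | [Na+].COCOc1cc(OCOC)c(C/C=C(\[O-])N2[C@@H](Cc3ccccc3)COC2=O)c(OC)c1CC=C(C)C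
F5 | step 11 | (4S)-4-benzyl-3-[(2R)-4-methoxy-2-{[2-methoxy-4,6-bis(methoxymethoxy)-3-(3-methylbut-2-en-1-yl)phenyl]methyl}pent-4-enoyl]-1,3-oxazolidin-2-one | COCOc1cc(OCOC)c(C[C@H](CC(=C)OC)C(=O)N2[C@@H](Cc3ccccc3)COC2=O)c(OC)c1CC=C(C)C
F6 | step 11 | (2R)-4-methoxy-2-{[2-methoxy-4,6-bis(methoxymethoxy)-3-(3-methylbut-2-en-1-yl)phenyl]methyl}pent-4-en-1-ol | COCOc1cc(OCOC)c(C[C@H](CC(=C)OC)CO)c(OC)c1CC=C(C)C
F7 | step 16 | methyl 4-[(3R)-5-methoxy-7-(methoxymethoxy)-6-(3-methylbut-2-en-1-yl)-3,4-dihydro-2H-chromen-3-yl]-3-oxobutanoate | COc1c(CC=C(C)C)c(OCOC)cc2c1C[C@H](CC(=O)CC(=O)OC)CO2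
F8 | step 16 | dilithium 1-methoxy-4-[(3R)-5-methoxy-7-(methoxymethoxy)-6-(3-methylbut-2-en-1-yl)-3,4-dihydro-2H-chromen-3-yl]buta-1,3-diene-1,3-diolate | [Li+].[Li+].COc1c(CC=C(C)C)c(OCOC)cc2c1C[C@H](C=C([O-])C=C([O-])OC)CO2
F9 | step 16 | dimethyl 4-[(3R)-5-methoxy-7-(methoxymethoxy)-6-(3-methylbut-2-en-1-yl)-3,4-dihydro-2H-chromen-3-yl]-3-oxoheptanedioate | COc1c(CC=C(C)C)c(OCOC)cc2c1C[C@H](C(CCC(=O)OC)C(=O)CC(=O)OC)CO2
F10 | step 16 | methyl 3-[(3R)-5-methoxy-7-(methoxymethoxy)-6-(3-methylbut-2-en-1-yl)-3,4-dihydro-2H-chromen-3-yl]-2,6-dioxocyclohexane-1-carboxylate | COc1c(CC=C(C)C)c(OCOC)cc2c1C[C@H](C1CCC(=O)C(C(=O)OC)C1=O)CO2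
F0 | step 17 | none | none
F11 | step 19 | 4-[(3R)-5-methoxy-7-(methoxymethoxy)-6-(3-methylbut-2-en-1-yl)-3,4-dihydro-2H-chromen-3-yl]-2-(3-methylbut-2-en-1-yl)-3-[(trimethylsilyl)oxy]phenol | COc1c(CC=C(C)C)c(OCOC)cc2c1C[C@H](c1ccc(O)c(CC=C(C)C)c1O[Si](C)(C)C)CO2
F0 | step 21 | none | none
A1 | alternative 1 | 3-methoxy-5-(methoxymethoxy)-4-(3-methylbut-2-en-1-yl)-2-[(4-methylbenzenesulfonyl)methyl]phenol | COc1c(CC=C(C)C)c(OCOC)cc(O)c1CS(=O)(=O)c1ccc(C)cc1
A2 | alternative 1 | 4-nitrophenyl 2-[5-(methoxymethoxy)-2,2-dimethyl-2H-chromen-8-yl]acetate | COCOc1ccc(CC(=O)Oc3ccc(cc3)[N+](=O)[O-])c2OC(C)(C)C=Cc12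
A3 | alternative 1 | 5-methoxy-3-(methoxymethoxy)-4-(3-methylbut-2-en-1-yl)-6-methylidenecyclohexa-2,4-dien-1-one | C=C1C(=O)C=C(OCOC)C(CC=C(C)C)=C1OC
A4 | alternative 1 | (3R)-5-methoxy-7-(methoxymethoxy)-3-[5-(methoxymethoxy)-2,2-dimethyl-2H-chromen-8-yl]-6-(3-methylbut-2-en-1-yl)-3,4-dihydro-2H-chromen-2-one | COc1c(CC=C(C)C)c(OCOC)cc2c1C[C@H](c1ccc(OCOC)c3c1OC(C)(C)C=C3)C(=O)O2
A5 | alternative 2 | 2-diazo-1-[(3R)-3-{2-[(2-methylbut-3-yn-2-yl)oxy]-4-[(triisopropylsilyl)oxy]phenyl}-3,4-dihydro-2H-pyran-6-yl]ethan-1-one | O=C(C=[N+]=[N-])C1=CC[C@H](c2ccc(O[Si](C(C)C)(C(C)C)C(C)C)cc2OC(C)(C)C#C)CO1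
A6 | alternative 2 | triisopropyl[(5-methylhex-4-en-1-yn-1-yl)oxy]silane | CC(C)=CCC#CO[Si](C(C)C)(C(C)C)C(C)C
A7 | alternative 2 | (3R)-6-(3-methylbut-2-en-1-yl)-3-{2-[(2-methylbut-3-yn-2-yl)oxy]-4-[(triisopropylsilyl)oxy]phenyl}-7-[(triisopropylsilyl)oxy]-3,4-dihydro-2H-chromen-5-ol | Oc1c(CC=C(C)C)c(O[Si](C(C)C)(C(C)C)C(C)C)cc2c1C[C@H](c1ccc(O[Si](C(C)C)(C(C)C)C(C)C)cc1OC(C)(C)C#C)CO2
A8 | alternative 3 | 3,5-bis(methoxymethoxy)-4-(3-methylbut-2-en-1-yl)phenol | COCOc1cc(O)cc(OCOC)c1CC=C(C)C
A9 | alternative 3 | 2-{2,2-dimethyl-5-[(triisopropylsilyl)oxy]-2H-chromen-8-yl}prop-2-enal | C=C(C=O)c1ccc(O[Si](C(C)C)(C(C)C)C(C)C)c2c1OC(C)(C)C=C2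
A10 | alternative 3 | (3R)-3-{2,2-dimethyl-5-[(triisopropylsilyl)oxy]-2H-chromen-8-yl}-5,7-bis(methoxymethoxy)-6-(3-methylbut-2-en-1-yl)-3,4-dihydro-2H-chromen-2-ol (mixture of anomers) | OC1Oc2cc(OCOC)c(CC=C(C)C)c(OCOC)c2C[C@@H]1c1ccc(O[Si](C(C)C)(C(C)C)C(C)C)c2c1OC(C)(C)C=C2
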